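**Retrosynthetic overview**
- The target diacetate comes from the free hexaol by acetylation of its two primary OH groups; the C(OH)(CH2OH)2 arm comes from an isopropenyl group by allylic oxidation and dihydroxylation.
- The five- and seven-membered rings are formed together, last, by transannular C1–C5 closure of a (4R,5R)-4,5-epoxygermacr-1(10)-en-6-ol with water capture at C10 (sets C1, C5, C10).
- The epoxide comes from the germacra-1(10),4-dien-6-ol by hydroxyl-directed epoxidation (sets C4, C5).
- The ten-membered ring is formed first, by enantioselective chromium-mediated closure of the C6–C7 bond of 12-bromofarnesal (sets C6, C7); this is the bond farnesyl diphosphate closes on the way to germacrene A.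
- 12-Bromofarnesal comes from (2E,6E)-farnesol in three steps.

Ring positions are given in germacrane/guaiane numbering throughout.

Assumption: the (S)-configured ligand of step 4 is taken to give the (1R)-carbinol; if a test run shows the opposite sense, the (R)-ligand is used and nothing else changes.

**Step 1**
Reactants: 1 (2E,6E)-farnesol
Product: 2 (2E,6E)-farnesal
Conditions: TEMPO (10 mol%), PhI(OAc)2 (1.1 equiv), CH2Cl2, rt
Reagents that add atoms: none
Why: Oxoammonium (TEMPO) oxidation takes the primary allylic alcohol to the enal without touching or isomerising the trisubstituted alkenes; no stereocentre is involved.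

**Step 2**
Reactants: 2 (2E,6E)-farnesal
Product: 3 (2E,6E,10E)-12-hydroxy-3,7,11-trimethyldodeca-2,6,10-trienal
Conditions: SeO2 (0.3 equiv), t-BuOOH (2.5 equiv), salicylic acid (10 mol%), CH2Cl2, 0 °C to rt, stopped at about 70% conversion
Reagents that add atoms: tert-butyl hydroperoxide, CC(C)(C)OO (source of the new oxygen, relayed through selenium dioxide, O=[Se]=O)
Why: Riley–Sharpless allylic oxidation (ene reaction, then [2,3]-sigmatropic shift) takes the (E)-methyl of the terminal isopropylidene group as it does in farnesyl esters, while the conjugated 2,3-alkene is too electron-poor to react.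

**Step 3**
Reactants: 3 (2E,6E,10E)-12-hydroxy-3,7,11-trimethyldodeca-2,6,10-trienal
Product: 4 (2E,6E,10E)-12-bromo-3,7,11-trimethyldodeca-2,6,10-trienal
Conditions: CBr4 (1.2 equiv), PPh3 (1.25 equiv), CH2Cl2, −20 to 0 °C; used at once
Reagents that add atoms: carbon tetrabromide, BrC(Br)(Br)Br
Why: Appel bromination of the primary allylic alcohol goes by SN2 at low temperature without allylic transposition, and the enal is inert to it.

**Step 4**
Reactants: 4 (2E,6E,10E)-12-bromo-3,7,11-trimethyldodeca-2,6,10-trienal
Product: 6 (1R,2E,6E,10S)-3,7-dimethyl-10-(prop-1-en-2-yl)cyclodeca-2,6-dien-1-ol, via silyl ether 5 (not isolated)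
Conditions: CrCl2 (10 mol%), (S)-N-[2-(4-isopropyl-4,5-dihydrooxazol-2-yl)-6-methylphenyl]methanesulfonamide (12 mol%), Et3N (20 mol%), Mn (3 equiv), Me3SiCl (2 equiv), THF, rt, 4 added over 12 h (final 3 mM); then K2CO3 (cat.), MeOH, 0 °C
Reagents that add atoms: chlorotrimethylsilane, C[Si](C)(C)Cl (silyl group of 5 only; removed again before 6)
Why: Proposed new method: Cr(II), regenerated by Mn, reduces the allylic bromide to a σ-allylchromium(III) that adds through its γ-carbon to the tethered aldehyde in a chair Zimmerman–Traxler transition state (trans C6/C7), the sulfonamide–oxazoline ligand on chromium selects the aldehyde face to give the (1R,10S) enantiomer, and Me3SiCl releases the product as silyl ether 5 and turns the catalyst over; the closest known reactions are the racemic CrCl2-mediated ten-membered ring closure of 12-bromofarnesal-type substrates and the ligand-controlled catalytic asymmetric Nozaki–Hiyama–Kishi allylation and crotylation of aldehydes.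

**Step 5**
Reactants: 6 (1R,2E,6E,10S)-3,7-dimethyl-10-(prop-1-en-2-yl)cyclodeca-2,6-dien-1-ol
Product: 8 (1R,4R,5S,6S,7S,10R)-guai-11-ene-4,6,10-triol, via epoxygermacrenol 7 (not isolated)
Conditions: VO(acac)2 (5 mol%), t-BuOOH (1.05 equiv), CH2Cl2, 0 °C; then solvent exchanged for acetone–H2O 3:1, HClO4 (10 mol%), 0 °C
Reagents that add atoms: tert-butyl hydroperoxide, CC(C)(C)OO (epoxide oxygen, later the C4 hydroxyl); water, O (C10 hydroxyl)
Why: Hydroxyl-directed vanadium epoxidation touches only the allylic C4=C5 alkene and, with H-6 eclipsing the alkene (A1,3 strain) in the crossed germacrene conformer, delivers oxygen to the exposed face syn to the OH (threo, 4R,5R, the parthenolide pattern); acid then triggers the transannular epoxy-alkene cyclisation in which C1 attacks C5 with inversion (H-1 and H-5 cis, C4–OH retained) and water adds anti at the tertiary C10, so C1, C5 and C10 are set in one event.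

**Step 6**
Reactants: 8 (1R,4R,5S,6S,7S,10R)-guai-11-ene-4,6,10-triol
Product: 9 (1R,4R,5S,6S,7S,10R)-guai-11(13)-ene-4,6,10,12-tetrol
Conditions: SeO2 (0.5 equiv), t-BuOOH (3 equiv), CH2Cl2, rt
Reagents that add atoms: tert-butyl hydroperoxide, CC(C)(C)OO (source of the new oxygen, relayed through selenium dioxide, O=[Se]=O)
Why: Riley–Sharpless allylic oxidation of the only alkene left takes the isopropenyl methyl (CH3 is preferred over the hindered C7 methine) and gives the 2-substituted allylic alcohol without touching any stereocentre.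

**Step 7**
Reactants: 9 (1R,4R,5S,6S,7S,10R)-guai-11(13)-ene-4,6,10,12-tetrol
Product: 10 (1R,4R,5S,6S,7R,10R)-guaiane-4,6,10,11,12,13-hexol
Conditions: OsO4 (2 mol%), NMO (1.5 equiv), acetone–H2O 4:1, rt
Reagents that add atoms: N-methylmorpholine N-oxide, C[N+]1([O-])CCOCC1, and water, O (the two new hydroxyls, relayed through osmium tetroxide, O=[Os](=O)(=O)=O)
Why: Upjohn dihydroxylation of the single 1,1-disubstituted alkene gives a carbinol carbon with two identical CH2OH arms, so no new stereocentre arises.

**Step 8**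
Reactants: 10 (1R,4R,5S,6S,7R,10R)-guaiane-4,6,10,11,12,13-hexol
Product: 11 (1R,4R,5S,6S,7R,10R)-4,6,10,11-tetrahydroxyguaiane-12,13-diyl diacetate (target)
Conditions: Ac2O (2.2 equiv), pyridine, CH2Cl2, −20 to 0 °C, no DMAP
Reagents that add atoms: acetic anhydride, CC(=O)OC(C)=O
Why: Kinetic acylation without DMAP takes the two primary hydroxyls far faster than the hindered secondary C6–OH and the three tertiary hydroxyls.

**Compound list**
1 | (2E,6E)-farnesol, (2E,6E)-3,7,11-trimethyldodeca-2,6,10-trien-1-ol | OC/C=C(C)/CC/C=C(C)/CCC=C(C)C | starting material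
2 | (2E,6E)-farnesal | O=C/C=C(C)/CC/C=C(C)/CCC=C(C)C | intermediate
3 | (2E,6E,10E)-12-hydroxy-3,7,11-trimethyldodeca-2,6,10-trienal | O=C/C=C(C)/CC/C=C(C)/CC/C=C(C)/CO | intermediate
4 | (2E,6E,10E)-12-bromo-3,7,11-trimethyldodeca-2,6,10-trienal | O=C/C=C(C)/CC/C=C(C)/CC/C=C(C)/CBr | intermediate
5 | trimethylsilyl ether of 6, [(1R,2E,6E,10S)-3,7-dimethyl-10-(prop-1-en-2-yl)cyclodeca-2,6-dien-1-yl]oxytrimethylsilane | C[Si](C)(C)O[C@@H]1/C=C(C)/CC/C=C(C)/CC[C@H]1C(C)=C | intermediate
6 | (1R,2E,6E,10S)-3,7-dimethyl-10-(prop-1-en-2-yl)cyclodeca-2,6-dien-1-ol, (6R,7S)-germacra-1(10)E,4E,11-trien-6-ol | O[C@@H]1/C=C(C)/CC/C=C(C)/CC[C@H]1C(C)=C | intermediate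
7 | (4R,5R,6S,7S)-4,5-epoxygermacra-1(10)E,11-dien-6-ol (trans-epoxide) | O[C@@H]1[C@H]2O[C@]2(C)CC/C=C(C)/CC[C@H]1C(C)=C | intermediate
8 | (1R,4R,5S,6S,7S,10R)-guai-11-ene-4,6,10-triol (1αH, 5αH; 4α-, 6α-, 10α-OH; 7β-isopropenyl) | CC(=C)[C@@H]1CC[C@@](C)(O)[C@@H]2CC[C@@](C)(O)[C@@H]2[C@H]1O | intermediate
9 | (1R,4R,5S,6S,7S,10R)-guai-11(13)-ene-4,6,10,12-tetrol | OCC(=C)[C@@H]1CC[C@@](C)(O)[C@@H]2CC[C@@](C)(O)[C@@H]2[C@H]1O | intermediate
10 | (1R,4R,5S,6S,7R,10R)-guaiane-4,6,10,11,12,13-hexol | OCC(O)(CO)[C@@H]1CC[C@@](C)(O)[C@@H]2CC[C@@](C)(O)[C@@H]2[C@H]1O | intermediate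
11 | (1R,4R,5S,6S,7R,10R)-4,6,10,11-tetrahydroxyguaiane-12,13-diyl diacetate, CNP0179913.1 | CC(=O)OCC(O)(COC(C)=O)[C@@H]1CC[C@@](C)(O)[C@@H]2CC[C@@](C)(O)[C@@H]2[C@H]1O | target

**Step count:** 8 steps in total; longest linear sequence 8 steps (fully linear from 1).

**Steps most likely to fail**

Step 4 (enantioselective macrocyclisation). The ee of a ligand-controlled ten-membered ring closure is unproven, and pinacol coupling or oligomerisation can erode the yield. The fallback sets out from 4 and closes the ring with stoichiometric CrCl2 in THF under high dilution, without ligand, to give the racemic trans-alcohol F1. Burkholderia cepacia lipase with vinyl acetate in MTBE then acylates the (1R)-enantiomer (Kazlauskas rule, the branched C10 side being the large group) to the acetate F2. F2 is separated from the unreacted antipode and methanolysed with K2CO3 in MeOH, which brings the route back at 6.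

Step 5 (epoxidation and hydrative transannular cyclisation). The C10 cation can lose a proton to give 1(10)-, 9- or 10(14)-alkenes, can be trapped by the C6 hydroxyl, or can take water from the wrong face. The fallback sets out from 6, runs the vanadium epoxidation alone and isolates the epoxide 7 on Et3N-deactivated silica. The rings are then closed in buffered formic acid (HCO2H, HCO2Na, CH2Cl2, −20 °C), where the cation is trapped by the bulk carboxylic acid as the C10 formate F3. K2CO3 in MeOH removes the formyl group and the route comes back at 8.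

Step 6 (allylic oxidation of the isopropenyl group on the free triol). Conversion can be low, the C7 methine can be attacked, and the product can over-oxidise to the enal. The fallback sets out from 8 and uses an ene-type chlorination with Ca(OCl)2 and solid CO2 in CH2Cl2–H2O at 0 °C to give the allylic chloride F4. KOAc in DMF at 60 °C converts it to the allylic acetate F5. OsO4/NMO dihydroxylation then gives the monoacetate pentaol F6 (both C11 epimers, which converge), and Ac2O (1.1 equiv) in pyridine at 0 °C acetylates the remaining primary hydroxyl, so the route comes back at 11.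

**Further compounds**
F1 | step 4 | racemic trans-3,7-dimethyl-10-(prop-1-en-2-yl)cyclodeca-2E,6E-dien-1-ol (1:1 mixture of 6 and its enantiomer) | O[C@@H]1/C=C(C)/CC/C=C(C)/CC[C@H]1C(C)=C.O[C@H]1/C=C(C)/CC/C=C(C)/CC[C@@H]1C(C)=C
F2 | step 4 | (1R,2E,6E,10S)-3,7-dimethyl-10-(prop-1-en-2-yl)cyclodeca-2,6-dien-1-yl acetate | CC(=O)O[C@@H]1/C=C(C)/CC/C=C(C)/CC[C@H]1C(C)=C
F3 | step 5 | (1R,4R,5S,6S,7S,10R)-4,6-dihydroxyguai-11-en-10-yl formate | CC(=C)[C@@H]1CC[C@@](C)(OC=O)[C@@H]2CC[C@@](C)(O)[C@@H]2[C@H]1O
F4 | step 6 | (1R,4R,5S,6S,7S,10R)-12-chloroguai-11(13)-ene-4,6,10-triol | ClCC(=C)[C@@H]1CC[C@@](C)(O)[C@@H]2CC[C@@](C)(O)[C@@H]2[C@H]1O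
F5 | step 6 | (1R,4R,5S,6S,7S,10R)-4,6,10-trihydroxyguai-11(13)-en-12-yl acetate | CC(=O)OCC(=C)[C@@H]1CC[C@@](C)(O)[C@@H]2CC[C@@](C)(O)[C@@H]2[C@H]1O
F6 | step 6 | (1R,4R,5S,6S,7R,10R)-4,6,10,11,13-pentahydroxyguaian-12-yl acetate (both C11 epimers) | CC(=O)OCC(O)(CO)[C@@H]1CC[C@@](C)(O)[C@@H]2CC[C@@](C)(O)[C@@H]2[C@H]1O
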